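**Plan**
1. Numbering: ring A is C1 (CMe2) to C6 (CH), the chain runs C7–C15 and C15'–C8' (CH2OH). The retrosynthesis cuts chain carbon C9 twice, at C8–C9 and at C9–CH3, giving an (E)-iodovinyl ring fragment (C1–C8), a 1,1-dibromo-heptaenoate (C9–C8') and Me2Zn.
2. Enabling feature: C9 is the one sp2 chain carbon that carries both a methyl group and the bond to the vinyl arm C7=C8 of ring A. In a 1,1-dibromoalkene at C9 the bromine trans to the C10–C11 polyene substituent reacts first, so both groups go on in one flask with defined C9=C10 geometry.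
3. The dibromide is cut at C9=C10 (dibromo-olefination) and C10'=C9' (Wittig) to a symmetric C14 dialdehyde, and that at C11=C12 and C11'=C12' to the C10 trienedial. The ring fragment is cut at C7=C8 (Takai), C6–C7 ([2,3] shift) and the C4–O oxirane back to ketoisophorone.
4. Forward: ring A is bought as a six-membered ring and carried through eight steps to the iodide. The chain grows C10 → C14 → C17 → C18 dibromide. The three components are joined, then ester reduction and desilylation finish the route.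
5. Stereochemistry: C3 (S) from asymmetric transfer hydrogenation. A temporary oxygen at C4 is placed cis to it by hydroxyl-directed epoxidation and relayed suprafacially to C6 (R) by the Wittig–Still shift. E-geometries come from the Takai step (C7=C8), from site-selective oxidative addition plus retentive methylation (C9=C10), from stabilised or equilibrating Wittig steps and from the all-E C10 dialdehyde.

Key step: step 12

Remark: in step 1 the (S,S)-catalyst is assumed to give the (S)-carbinol by the usual model for conjugated ketones (enone alkene in the place of the arene); if the sense were opposite, the (R,R)-catalyst would be used with no other change.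

Step 1
Reactants: 1 2,6,6-trimethylcyclohex-2-ene-1,4-dione (ketoisophorone)
Product: 2 (4S)-4-hydroxy-2,6,6-trimethylcyclohex-2-en-1-one
Conditions: RuCl[(S,S)-TsDPEN](p-cymene) (0.5 mol %), HCO2H/Et3N (5:2), CH2Cl2, 25 °C
Reagents that add atoms: none
Why: Noyori-type asymmetric transfer hydrogenation reduces only the accessible C4 carbonyl (the C1 carbonyl is buried between CMe2 and C(Me)=), and the chiral Ru–H/N–H catalyst tells the alkene side from the CH2 side of that ketone, which should set the carbinol centre (C3 of the target) as S.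

Step 2
Reactants: 2 (4S)-4-hydroxy-2,6,6-trimethylcyclohex-2-en-1-one
Product: 3 (1S,5S,6S)-5-hydroxy-1,3,3-trimethyl-7-oxabicyclo[4.1.0]heptan-2-one
Conditions: t-BuOOH (2.5 equiv, anhydrous), n-BuLi (2.0 equiv), THF, –78 → –20 °C; then H2O
Reagents that add atoms: tert-butyl hydroperoxide, CC(C)(C)OO
Why: Hydroxyl-directed Weitz–Scheffer (nucleophilic) epoxidation, in which the lithium-bound γ-hydroxyl holds t-BuOOLi and delivers the peroxide to the β-carbon on its own face, so the oxirane should form cis to the hydroxyl.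

Step 3
Reactants: 3 (1S,5S,6S)-5-hydroxy-1,3,3-trimethyl-7-oxabicyclo[4.1.0]heptan-2-one
Product: 4 (1S,5S,6S)-1,3,3-trimethyl-5-[(triisopropylsilyl)oxy]-7-oxabicyclo[4.1.0]heptan-2-one
Conditions: i-Pr3SiOTf (1.2 equiv), 2,6-lutidine (2 equiv), CH2Cl2, –78 → 0 °C
Reagents that add atoms: triisopropylsilyl trifluoromethanesulfonate, CC(C)[Si](C(C)C)(C(C)C)OS(=O)(=O)C(F)(F)F
Why: Standard silylation of a secondary alcohol with a silyl triflate; the bulky triisopropylsilyl group is chosen because it resists O-to-O migration towards the neighbouring alkoxide of step 5.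

Step 4
Reactants: 4 (1S,5S,6S)-1,3,3-trimethyl-5-[(triisopropylsilyl)oxy]-7-oxabicyclo[4.1.0]heptan-2-one
Product: 6 (1R,6S)-2,4,4-trimethyl-6-[(triisopropylsilyl)oxy]cyclohex-2-en-1-ol, via epoxy hydrazone 5 (not isolated)
Conditions: N2H4·H2O (3 equiv), AcOH (0.2 equiv), MeOH, 0 °C → rt
Reagents that add atoms: none
Why: Wharton transposition, in which the α,β-epoxy hydrazone opens to an allylic diazene that loses N2; the alkene moves to C5=C6 and the former oxirane C4–O bond is untouched, so the allylic hydroxyl stays cis to the silyloxy group.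

Step 5
Reactants: 6 (1R,6S)-2,4,4-trimethyl-6-[(triisopropylsilyl)oxy]cyclohex-2-en-1-ol
Product: 7 tributyl[({(1R,6S)-2,4,4-trimethyl-6-[(triisopropylsilyl)oxy]cyclohex-2-en-1-yl}oxy)methyl]stannane
Conditions: KH (1.3 equiv), THF, 0 °C; Bu3SnCH2I (1.3 equiv), 0 °C → rt
Reagents that add atoms: (iodomethyl)tributylstannane, CCCC[Sn](CCCC)(CCCC)CI
Why: Williamson etherification of the potassium alkoxide with the reactive α-stannyl iodide (first half of the Wittig–Still protocol), which touches no stereocentre.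

Step 6
Reactants: 7 tributyl[({(1R,6S)-2,4,4-trimethyl-6-[(triisopropylsilyl)oxy]cyclohex-2-en-1-yl}oxy)methyl]stannane
Product: 9 {(1R,4S)-2,6,6-trimethyl-4-[(triisopropylsilyl)oxy]cyclohex-2-en-1-yl}methanol, via lithiomethyl ether 8 (not isolated)
Conditions: n-BuLi (1.5 equiv), THF, –78 °C; then H2O at –78 °C
Reagents that add atoms: none
Why: Wittig–Still [2,3]-sigmatropic rearrangement, in which tin–lithium exchange gives an α-alkoxymethyllithium whose carbon bonds to C6 on the face of the breaking C4–O bond (suprafacial five-membered transition state, the C4–O bond held pseudoaxial by A(1,2) strain with the C5 methyl); this should set C6 as R with the CH2OH group cis to the silyloxy group and restore the C4=C5 ring alkene.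

Step 7
Reactants: 9 {(1R,4S)-2,6,6-trimethyl-4-[(triisopropylsilyl)oxy]cyclohex-2-en-1-yl}methanol
Product: 10 (1R,4S)-2,6,6-trimethyl-4-[(triisopropylsilyl)oxy]cyclohex-2-ene-1-carbaldehyde
Conditions: Dess–Martin periodinane (1.3 equiv), pyridine (3 equiv), CH2Cl2, 0 °C → rt
Reagents that add atoms: none
Why: Dess–Martin oxidation under buffered, non-basic conditions, so the β,γ-unsaturated aldehyde should neither epimerise at C6 nor move its alkene into conjugation.

Step 8
Reactants: 10 (1R,4S)-2,6,6-trimethyl-4-[(triisopropylsilyl)oxy]cyclohex-2-ene-1-carbaldehyde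
Product: 11 {[(1S,4R)-4-[(E)-2-iodoethenyl]-3,5,5-trimethylcyclohex-2-en-1-yl]oxy}triisopropylsilane
Conditions: CrCl2 (6 equiv), CHI3 (2 equiv), THF/1,4-dioxane (1:6), 0 °C → rt, dark
Reagents that add atoms: iodoform, IC(I)I
Why: Takai olefination, in which the geminal dichromium species from CHI3 and divalent chromium adds to the aldehyde and eliminates to the (E)-iodoalkene; the α-branched substituent reinforces E selectivity and the neutral medium spares C6.

Step 9
Reactants: 12 (2E,4E,6E)-2,7-dimethylocta-2,4,6-trienedial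
Product: 14 (2E,4E,6E,8E,10E)-4,9-dimethyldodeca-2,4,6,8,10-pentaenedial, via bis(dioxolane) pentaene 13 (not isolated)
Conditions: (1,3-dioxolan-2-ylmethyl)triphenylphosphonium bromide (2.4 equiv), t-BuOK (2.4 equiv), THF, 0 °C → rt; then 1 M HCl, THF, rt
Reagents that add atoms: (1,3-dioxolan-2-ylmethyl)triphenylphosphonium bromide, [Br-].C1COC(C[P+](c2ccccc2)(c2ccccc2)c2ccccc2)O1; water, O
Why: Twofold Wittig reaction with the acetal-masked formylmethyl ylide followed by acid hydrolysis, the standard two-carbon vinylogation of an enal; the acid also equilibrates the two new C=C bonds of the conjugated dialdehyde to E.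

Step 10
Reactants: 14 (2E,4E,6E,8E,10E)-4,9-dimethyldodeca-2,4,6,8,10-pentaenedial
Product: 15 ethyl (2E,4E,6E,8E,10E,12E)-2,6,11-trimethyl-14-oxotetradeca-2,4,6,8,10,12-hexaenoate
Conditions: 14 (3 equiv), Ph3P=C(CH3)CO2Et (1 equiv, slow addition), CH2Cl2, rt; excess 14 recovered
Reagents that add atoms: (1-ethoxycarbonylethylidene)triphenylphosphorane, CCOC(=O)C(C)=P(c1ccccc1)(c1ccccc1)c1ccccc1
Why: Wittig reaction of a stabilised α-methyl ylide, reliably E-selective for the trisubstituted enoate; the excess of symmetric dialdehyde limits double olefination to the easily separated diester.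

Step 11
Reactants: 15 ethyl (2E,4E,6E,8E,10E,12E)-2,6,11-trimethyl-14-oxotetradeca-2,4,6,8,10,12-hexaenoate
Product: 16 ethyl (2E,4E,6E,8E,10E,12E)-15,15-dibromo-2,6,11-trimethylpentadeca-2,4,6,8,10,12,14-heptaenoate
Conditions: CBr4 (2 equiv), PPh3 (4 equiv), Et3N (1 equiv), CH2Cl2, 0 °C, dark
Reagents that add atoms: tetrabromomethane, BrC(Br)(Br)Br
Why: Ramirez dibromo-olefination (first stage of the Corey–Fuchs sequence), in which Ph3P=CBr2 formed in the flask converts the aldehyde into the 1,1-dibromoalkene without touching the ester or the polyene geometry.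

Step 12
Reactants: 11 {[(1S,4R)-4-[(E)-2-iodoethenyl]-3,5,5-trimethylcyclohex-2-en-1-yl]oxy}triisopropylsilane; 16 ethyl (2E,4E,6E,8E,10E,12E)-15,15-dibromo-2,6,11-trimethylpentadeca-2,4,6,8,10,12,14-heptaenoate
Product: 20 ethyl (2E,4E,6E,8E,10E,12E,14E,16E)-2,6,11,15-tetramethyl-17-{(1R,4S)-2,6,6-trimethyl-4-[(triisopropylsilyl)oxy]cyclohex-2-en-1-yl}heptadeca-2,4,6,8,10,12,14,16-octaenoate, via alkenyllithium 17 (not isolated), via alkenylzinc bromide 18 (not isolated), via bromo octaenoate 19 (not isolated)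
Conditions: 11, t-BuLi (2.1 equiv), Et2O, –78 °C; ZnBr2 (1.1 equiv) in THF, –78 → 0 °C; 16 (0.9 equiv), PdCl2(DPEphos) (5 mol %), THF, 0 → 23 °C; then Me2Zn (2 equiv), Pd(P(t-Bu)3)2 (5 mol %), 23 °C, dark
Reagents that add atoms: dimethylzinc, C[Zn]C
Why: Iodine–lithium exchange and transmetalation give the (E)-alkenylzinc bromide 18 with retention; zerovalent palladium then inserts into the C9–Br bond of 16 that is trans to the C10–C11 polyene substituent (the cis bromine is shielded by it), transmetalation with 18 and reductive elimination form the C8–C9 bond, and the remaining hindered C9–Br bond of 19 is coupled with Me2Zn under Pd(P(t-Bu)3)2 to form the C9–CH3 bond. The closest known reaction type is the one-pot Negishi sequence of trans-selective monoalkenylation of a 1,1-dibromo-1-alkene followed by methylation, which gives (1E)-2-methyl-1,3-dienes. No ring is closed and no stereocentre is created; the C7=C8 geometry is carried over from iodide 11, and the C9=C10 geometry follows from the site of the first oxidative addition together with retention in the second coupling. The step needs mono- over bis-alkenylation and retention over the palladium-mediated E/Z inversion known for 2-bromo-1,3-dienes: the first is secured by the steric difference between the two bromines, one equivalent of 18 and the wide-bite-angle DPEphos ligand, the second by the bulky monophosphine P(t-Bu)3, which favours fast transmetalation and reductive elimination over isomerisation of the dienylpalladium intermediate. The neutral, base-free medium should leave the doubly allylic C6–H, the ester and the silyl ether untouched.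

Step 13
Reactants: 20 ethyl (2E,4E,6E,8E,10E,12E,14E,16E)-2,6,11,15-tetramethyl-17-{(1R,4S)-2,6,6-trimethyl-4-[(triisopropylsilyl)oxy]cyclohex-2-en-1-yl}heptadeca-2,4,6,8,10,12,14,16-octaenoate
Product: 21 (2E,4E,6E,8E,10E,12E,14E,16E)-2,6,11,15-tetramethyl-17-{(1R,4S)-2,6,6-trimethyl-4-[(triisopropylsilyl)oxy]cyclohex-2-en-1-yl}heptadeca-2,4,6,8,10,12,14,16-octaen-1-ol
Conditions: i-Bu2AlH (2.5 equiv), CH2Cl2, –78 °C; aq. potassium sodium tartrate
Reagents that add atoms: none
Why: Hydride reduction of a conjugated ester with i-Bu2AlH gives the allylic alcohol by 1,2-reduction at low temperature, compatible with the silyl ether and the polyene.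

Step 14
Reactants: 21 (2E,4E,6E,8E,10E,12E,14E,16E)-2,6,11,15-tetramethyl-17-{(1R,4S)-2,6,6-trimethyl-4-[(triisopropylsilyl)oxy]cyclohex-2-en-1-yl}heptadeca-2,4,6,8,10,12,14,16-octaen-1-ol
Product: 22 (2E,4E,6E,8E,10E,12E,14E,16E)-17-[(1R,4S)-4-hydroxy-2,6,6-trimethylcyclohex-2-en-1-yl]-2,6,11,15-tetramethylheptadeca-2,4,6,8,10,12,14,16-octaen-1-ol
Conditions: Bu4NF (1 M in THF, 1.5 equiv), THF, 0 °C → rt, dark
Reagents that add atoms: none
Why: Fluoride-mediated silyl ether cleavage under near-neutral conditions avoids the acid that would ionise either allylic alcohol or shift the C4=C5 alkene.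

**Compound list**
1 | 2,6,6-trimethylcyclohex-2-ene-1,4-dione | CC1=CC(=O)CC(C)(C)C1=O | starting material
2 | (4S)-4-hydroxy-2,6,6-trimethylcyclohex-2-en-1-one | CC1=C[C@@H](O)CC(C)(C)C1=O | intermediate
3 | (1S,5S,6S)-5-hydroxy-1,3,3-trimethyl-7-oxabicyclo[4.1.0]heptan-2-one | C[C@]1(O2)[C@@H]2[C@@H](O)CC(C)(C)C1=O | intermediate
4 | (1S,5S,6S)-1,3,3-trimethyl-5-[(triisopropylsilyl)oxy]-7-oxabicyclo[4.1.0]heptan-2-one | C[C@]1(O2)[C@@H]2[C@@H](O[Si](C(C)C)(C(C)C)C(C)C)CC(C)(C)C1=O | intermediate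
5 | hydrazone of 4 (epoxy hydrazone) | C[C@]1(O2)[C@@H]2[C@@H](O[Si](C(C)C)(C(C)C)C(C)C)CC(C)(C)C1=NN | intermediate
6 | (1R,6S)-2,4,4-trimethyl-6-[(triisopropylsilyl)oxy]cyclohex-2-en-1-ol | CC1=CC(C)(C)C[C@H](O[Si](C(C)C)(C(C)C)C(C)C)[C@@H]1O | intermediate
7 | tributyl[({(1R,6S)-2,4,4-trimethyl-6-[(triisopropylsilyl)oxy]cyclohex-2-en-1-yl}oxy)methyl]stannane | CC1=CC(C)(C)C[C@H](O[Si](C(C)C)(C(C)C)C(C)C)[C@@H]1OC[Sn](CCCC)(CCCC)CCCC | intermediate
8 | lithiomethyl ether of 6 | CC1=CC(C)(C)C[C@H](O[Si](C(C)C)(C(C)C)C(C)C)[C@@H]1OC[Li] | intermediate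
9 | {(1R,4S)-2,6,6-trimethyl-4-[(triisopropylsilyl)oxy]cyclohex-2-en-1-yl}methanol | CC1=C[C@@H](O[Si](C(C)C)(C(C)C)C(C)C)CC(C)(C)[C@H]1CO | intermediate
10 | (1R,4S)-2,6,6-trimethyl-4-[(triisopropylsilyl)oxy]cyclohex-2-ene-1-carbaldehyde | CC1=C[C@@H](O[Si](C(C)C)(C(C)C)C(C)C)CC(C)(C)[C@H]1C=O | intermediate
11 | {[(1S,4R)-4-[(E)-2-iodoethenyl]-3,5,5-trimethylcyclohex-2-en-1-yl]oxy}triisopropylsilane | CC1=C[C@@H](O[Si](C(C)C)(C(C)C)C(C)C)CC(C)(C)[C@H]1/C=C/I | intermediate
12 | (2E,4E,6E)-2,7-dimethylocta-2,4,6-trienedial | O=C/C(C)=C/C=C/C=C(C)/C=O | starting material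
13 | bis(1,3-dioxolane) of 14, mixture of isomers at the two new C=C bonds | C1COC(O1)C=C/C(C)=C/C=C/C=C(C)/C=CC1OCCO1 | intermediate
14 | (2E,4E,6E,8E,10E)-4,9-dimethyldodeca-2,4,6,8,10-pentaenedial | O=C/C=C/C(C)=C/C=C/C=C(C)/C=C/C=O | intermediate
15 | ethyl (2E,4E,6E,8E,10E,12E)-2,6,11-trimethyl-14-oxotetradeca-2,4,6,8,10,12-hexaenoate | CCOC(=O)/C(C)=C/C=C/C(C)=C/C=C/C=C(C)/C=C/C=O | intermediate
16 | ethyl (2E,4E,6E,8E,10E,12E)-15,15-dibromo-2,6,11-trimethylpentadeca-2,4,6,8,10,12,14-heptaenoate | CCOC(=O)/C(C)=C/C=C/C(C)=C/C=C/C=C(C)/C=C/C=C(Br)Br | intermediate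
17 | (E)-alkenyllithium from 11 | CC1=C[C@@H](O[Si](C(C)C)(C(C)C)C(C)C)CC(C)(C)[C@H]1/C=C/[Li] | intermediate
18 | (E)-alkenylzinc bromide from 11 | CC1=C[C@@H](O[Si](C(C)C)(C(C)C)C(C)C)CC(C)(C)[C@H]1/C=C/[Zn]Br | intermediate
19 | ethyl (2E,4E,6E,8E,10E,12E,14Z,16E)-15-bromo-2,6,11-trimethyl-17-{(1R,4S)-2,6,6-trimethyl-4-[(triisopropylsilyl)oxy]cyclohex-2-en-1-yl}heptadeca-2,4,6,8,10,12,14,16-octaenoate | CC1=C[C@@H](O[Si](C(C)C)(C(C)C)C(C)C)CC(C)(C)[C@H]1/C=C/C(Br)=C/C=C/C(C)=C/C=C/C=C(C)/C=C/C=C(\C)C(=O)OCC | intermediate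
20 | ethyl (2E,4E,6E,8E,10E,12E,14E,16E)-2,6,11,15-tetramethyl-17-{(1R,4S)-2,6,6-trimethyl-4-[(triisopropylsilyl)oxy]cyclohex-2-en-1-yl}heptadeca-2,4,6,8,10,12,14,16-octaenoate | CC1=C[C@@H](O[Si](C(C)C)(C(C)C)C(C)C)CC(C)(C)[C@H]1/C=C/C(C)=C/C=C/C(C)=C/C=C/C=C(C)/C=C/C=C(\C)C(=O)OCC | intermediate
21 | (2E,4E,6E,8E,10E,12E,14E,16E)-2,6,11,15-tetramethyl-17-{(1R,4S)-2,6,6-trimethyl-4-[(triisopropylsilyl)oxy]cyclohex-2-en-1-yl}heptadeca-2,4,6,8,10,12,14,16-octaen-1-ol | CC1=C[C@@H](O[Si](C(C)C)(C(C)C)C(C)C)CC(C)(C)[C@H]1/C=C/C(C)=C/C=C/C(C)=C/C=C/C=C(C)/C=C/C=C(\C)CO | intermediate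
22 | (2E,4E,6E,8E,10E,12E,14E,16E)-17-[(1R,4S)-4-hydroxy-2,6,6-trimethylcyclohex-2-en-1-yl]-2,6,11,15-tetramethylheptadeca-2,4,6,8,10,12,14,16-octaen-1-ol | CC1=C[C@@H](O)CC(C)(C)[C@H]1/C=C/C(C)=C/C=C/C(C)=C/C=C/C=C(C)/C=C/C=C(\C)CO | target

**Step count and risks**
Total steps: 14. Longest linear sequence: 11 (steps 1–8, 12, 13, 14).

Steps most likely to fail:

Step 2. The peroxide may be delivered to the face away from the hydroxyl (poor facial selectivity), which would place the temporary C4 oxygen trans to the C3 oxygen and lead to the wrong C6 epimer after the suprafacial shift. The fallback sets out from 2 and accepts the sterically controlled anti epoxidation, then corrects C4 by inversion. Compound 2 is silylated (i-Pr3SiOTf, 2,6-lutidine) to (4S)-2,6,6-trimethyl-4-[(triisopropylsilyl)oxy]cyclohex-2-en-1-one F1. Alkaline H2O2 (NaOH, MeOH, 0 °C) should then add anti to the bulky silyloxy group to give (1R,5S,6R)-1,3,3-trimethyl-5-[(triisopropylsilyl)oxy]-7-oxabicyclo[4.1.0]heptan-2-one F2. Wharton transposition (N2H4·H2O, AcOH, MeOH) gives the trans allylic alcohol (1S,6S)-2,4,4-trimethyl-6-[(triisopropylsilyl)oxy]cyclohex-2-en-1-ol F3. Mitsunobu inversion (PPh3, diisopropyl azodicarboxylate, 4-nitrobenzoic acid, THF) gives (1R,6S)-2,4,4-trimethyl-6-[(triisopropylsilyl)oxy]cyclohex-2-en-1-yl 4-nitrobenzoate F4. Methanolysis (K2CO3, MeOH) comes back to the route at 6.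

Step 6. A [1,2]-shift or simple protonation of the α-alkoxymethyllithium may outrun the [2,3]-shift, because the alkene terminus C6 lies next to the quaternary C1. The fallback sets out from 6 and uses a neutral carbene [2,3]-shift that delivers the C7 carbon already at the carbonyl oxidation level. Heating 6 with N,N-dimethylformamide dimethyl acetal (xylene, 150 °C, removal of methanol) should pass through the alkoxy(dimethylamino)carbene and give, suprafacially, (1R,4S)-N,N,2,6,6-pentamethyl-4-[(triisopropylsilyl)oxy]cyclohex-2-ene-1-carboxamide F5. Partial reduction with Cp2Zr(H)Cl (THF, rt) comes back to the route at aldehyde 10, and steps 5–7 are skipped.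

Step 12. In the one-pot sequence the C9=C10 geometry may be eroded during the second coupling, or the dibromide may be consumed by twofold alkenylation and polyene degradation in the presence of excess organozinc. The fallback sets out from 11 and 16 and separates the two bond formations with a boron nucleophile and an isolated intermediate. Iodide 11 is converted (t-BuLi, Et2O, –78 °C; then 2-isopropoxy-4,4,5,5-tetramethyl-1,3,2-dioxaborolane) into triisopropyl({(1S,4R)-3,5,5-trimethyl-4-[(E)-2-(4,4,5,5-tetramethyl-1,3,2-dioxaborolan-2-yl)ethenyl]cyclohex-2-en-1-yl}oxy)silane F6. A trans-selective Suzuki–Miyaura coupling of F6 with 16 (Pd2(dba)3, tri(2-furyl)phosphine, Cs2CO3, dioxane/H2O, rt) gives bromide 19, which is now isolated and purified. A second Suzuki–Miyaura coupling of 19 with trimethylboroxine (PdCl2(dppf), Cs2CO3, dioxane, 60 °C) comes back to the route at 20.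

Further compounds
F1 | step 2 | (4S)-2,6,6-trimethyl-4-[(triisopropylsilyl)oxy]cyclohex-2-en-1-one | CC1=C[C@@H](O[Si](C(C)C)(C(C)C)C(C)C)CC(C)(C)C1=O
F2 | step 2 | (1R,5S,6R)-1,3,3-trimethyl-5-[(triisopropylsilyl)oxy]-7-oxabicyclo[4.1.0]heptan-2-one | C[C@@]1(O2)[C@H]2[C@@H](O[Si](C(C)C)(C(C)C)C(C)C)CC(C)(C)C1=O
F3 | step 2 | (1S,6S)-2,4,4-trimethyl-6-[(triisopropylsilyl)oxy]cyclohex-2-en-1-ol | CC1=CC(C)(C)C[C@H](O[Si](C(C)C)(C(C)C)C(C)C)[C@H]1O
F4 | step 2 | (1R,6S)-2,4,4-trimethyl-6-[(triisopropylsilyl)oxy]cyclohex-2-en-1-yl 4-nitrobenzoate | CC1=CC(C)(C)C[C@H](O[Si](C(C)C)(C(C)C)C(C)C)[C@@H]1OC(=O)c1ccc(cc1)[N+](=O)[O-]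
F5 | step 6 | (1R,4S)-N,N,2,6,6-pentamethyl-4-[(triisopropylsilyl)oxy]cyclohex-2-ene-1-carboxamide | CC1=C[C@@H](O[Si](C(C)C)(C(C)C)C(C)C)CC(C)(C)[C@H]1C(=O)N(C)C
F6 | step 12 | triisopropyl({(1S,4R)-3,5,5-trimethyl-4-[(E)-2-(4,4,5,5-tetramethyl-1,3,2-dioxaborolan-2-yl)ethenyl]cyclohex-2-en-1-yl}oxy)silane | CC1=C[C@@H](O[Si](C(C)C)(C(C)C)C(C)C)CC(C)(C)[C@H]1/C=C/B1OC(C)(C)C(C)(C)O1
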